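A small charge of free catalyst, 2.5 mM in delta, was where I began, because I wanted to know how much target any of these flasks could still hold at its end, whatever the catalyst did.

| setting | green | amber | delta | theta | gamma | alpha |
|---|---|---|---|---|---|---|
| starting material | 0.057 M | 0.057 M | 0.057 M | 0.057 M | 0.057 M | 0.057 M |
| second substrate | 0.0285 M | 0.0285 M | 0.0285 M | 0.0285 M | 0.0285 M | 0.0285 M |
| free catalyst | 3.7 mM | 110 mM | 2.5 mM | 8.0 mM | 25 mM | 80 mM |
| remark | run made earlier | run made earlier |  |  |  |  |
| time |  |  | 1.0 h | 1.0 h | 1.0 h | 1.0 h |

| run | time / min | target / % |
|---|---|---|
| green | 8.00 | 15 |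
| green | 15.0 | 17 |
| green | 25.0 | 19 |
| green | 30.0 | 10 |
| green | 40.0 | 8 |
| amber | 4.00 | 74 |
| amber | 10.0 | 52 |
| amber | 20.0 | 28 |
| amber | 30.0 | 10 |
| amber | 40.0 | 6 |

(readings scatter by 1.5 percentage points)

- the analysis behind the earlier runs scatters by 1.5 percentage points, standard deviation
- "hardly changes" means that all values lie within two and a half points (for a concentration: within two and a half percent of the largest)

1. [target] at the end for delta, theta, gamma, alpha, in this order
2. the course of these numbers from the first flask to the last (rises all the way / rises, then falls / hardly changes / falls all the way / falls, then rises)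

Amber fell from 74% to 6% between 4.00 min and 40.0 min, so I read a loss constant of 0.0698 min⁻¹. Amber's first three readings alone give 0.0607 min⁻¹ and its last three 0.0770 min⁻¹, so I took the loss as roughly first order in target, and I assumed the same constant for the smaller charges of catalyst, an assumption that green's readings do not test. Its inverse is my holding time, the minutes' worth of making that a flask holds once making and loss balance (a quasi-steady state): 14.3 min.

My zero of the scale was the even case, with the charge turned to target steadily through 1.0 h, which leaves about 0.0134 M. For the floor I took the whole charge made at once, as amber nearly did, since its readings trace back to 97.9%. That leaves 8.66 × 10⁻⁴ M. To tighten the top I used green, whose target fell more slowly between 30.0 min and 40.0 min than loss alone asks, so I took it that making continued. Held steady, that making gives roughly 0.00350 M, and I committed to the row lying between floor and top.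

The forecast gave 0.007 M, 0.02 M, 0.033 M and 0.004 M, a row that rises, then falls. It said “I take decay as roughly first order in catalyst”, where I did not. Its middle values stood above my even case, and its outer values above my top.

The flasks gave 0.00187 M, 0.00323 M, 0.00114 M and 9.79 × 10⁻⁴ M, a row that rises, then falls, inside my bracket.

    starting material + free catalyst ⇌ catalyst intermediate A (K = 4100 M⁻¹, k = 0.445 M⁻¹ s⁻¹)
    catalyst intermediate A → free catalyst + target (k = 0.0165 s⁻¹)
    second substrate + free catalyst ⇌ catalyst intermediate B (K = 35.0 M⁻¹, k = 0.511 M⁻¹ s⁻¹)
    catalyst intermediate B → free catalyst + second product (k = 0.0394 s⁻¹)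
    2 second substrate → self-condensation product (k = 0.0656 M⁻¹ s⁻¹)
    target → over-reaction product (k = 0.00113 s⁻¹)
    catalyst intermediate A → spent catalyst (k = 0.00184 s⁻¹)

At 0.500 h, gamma held 0% of its starting material and 15.3% target. The holding time carries that target to 1.89% at the end, and gamma stood at 2.00%. In delta, the holding time puts the final loss of target at 0.131 mM min⁻¹, and making ran at 0.367 of the loss.

The earlier runs and the new flask come from a simulation for substances that don't exist; the scatter is artificial.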